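**Strategy.** Ring C is cut across two bonds, C2–C3 and C4–C4a, so that the flavanone becomes a 3,4-dimethoxybenzyl aryl ether plus a two-carbon enol ether. In the key step DDQ removes hydride from C2, which is benzylic to ring B and bound to O1. The resulting aryl oxocarbenium ion (O1=C2 with C8a=C4a of ring A, a cationic 2-oxadiene) undergoes a chiral-phosphate-controlled oxa-Povarov [4+2] annulation with ethyl vinyl ether, forming both bonds and the C2 stereocentre at once. Because the 3,4,5-trimethoxyphenoxy ring A is symmetric, either ortho carbon can become C4a. Oxidation at C4 and peri-selective 5-O-demethylation finish the synthesis.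

Key step: step 2

Numbering used: flavanone numbering, O1, C2, C3, C4 (ring C), C4a, C5–C8, C8a (ring A); ring B is the 3,4-dimethoxyphenyl group on C2. The target is the (2S) enantiomer.

Assumption: the facial preference imposed by a given enantiomer of the chiral phosphate cannot be predicted with certainty; the (R) acid is written, and its mirror image is taken if it should favour the (2R) series. Any C4 epimer of 6 converges on 7 in step 3.

**Step 1**
Reactants: 1 3,4,5-trimethoxyphenol; 2 3,4-dimethoxybenzyl chloride
Product: 3 5-[(3,4-dimethoxybenzyl)oxy]-1,2,3-trimethoxybenzene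
Conditions: K2CO3, KI (cat.), DMF, 40 °C
Reagents that add atoms: none
Why: Williamson ether synthesis: the phenoxide of 1 displaces chloride from the activated benzylic chloride 2 by SN2, and the carbonate/dipolar aprotic medium favours O- over C-alkylation of the electron-rich phenol.

**Step 2**
Reactants: 3 5-[(3,4-dimethoxybenzyl)oxy]-1,2,3-trimethoxybenzene; 4 ethyl vinyl ether
Product: 6 (2S,4S)-2-(3,4-dimethoxyphenyl)-4-ethoxy-5,6,7-trimethoxychromane, via DDQH mixed acetal 5 (not isolated)
Conditions: DDQ (2,3-dichloro-5,6-dicyano-1,4-benzoquinone, 1.05 equiv), 4 Å MS, CH2Cl2, 0 °C to rt; then (R)-TRIP [(R)-3,3'-bis(2,4,6-triisopropylphenyl)-1,1'-binaphthyl-2,2'-diyl hydrogen phosphate, 10 mol %], 4 (3 equiv), toluene/CH2Cl2, −60 °C; Et3N quench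
Reagents that add atoms: none
Why: Proposed new method: DDQ abstracts hydride from C2–H, the only C–H that is both benzylic to the electron-rich ring B and alpha to O1, and the cation is stored as DDQH acetal 5, which the chiral phosphoric acid re-ionises (DDQH2 precipitates) to an aryl oxocarbenium/chiral phosphate ion pair, a cationic 2-oxadiene (O1=C2 with C8a=C4a). Ethyl vinyl ether adds through its CH2 terminus to C2 and the new ethoxycarbenium carbon C4 is captured by C4a, a formal inverse-electron-demand [4+2] annulation; the closest known reactions are the Lewis-acid oxa-Povarov reaction of aryl oxocarbenium ions with alkenes and the chiral-phosphoric-acid-catalysed Povarov reaction of N-aryl imines with vinyl ethers. Ring C closes in the second bond formation by Friedel–Crafts attack of C4a on C4, 6-endo-trig with respect to the arene bond C8a=C4a, with the C4=O+ bond remaining exocyclic. C2 is set in the first C–C bond formation by the phosphate counter-anion, which shields one face of the planar oxocarbenium ion; C4 should follow as cis through the compact endo-type arrangement and is erased in step 3. The step needs a single regiochemistry of arene attack, which is secured because both ortho carbons of the symmetric 3,4,5-trimethoxyphenoxy ring are identical, and it needs the vinyl ether to meet no free DDQ, which is secured by adding it only after the oxidation is complete.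

**Step 3**
Reactants: 6 (2S,4S)-2-(3,4-dimethoxyphenyl)-4-ethoxy-5,6,7-trimethoxychromane
Product: 7 (S)-2-(3,4-dimethoxyphenyl)-5,6,7-trimethoxychroman-4-one
Conditions: DDQ (1.2 equiv), CH2Cl2/pH 7 phosphate buffer (10:1), 0 °C
Reagents that add atoms: water, O
Why: Oxidative cleavage of an electron-rich benzylic ether by DDQ (the reaction type used to remove dimethoxybenzyl ethers): hydride is abstracted from C4–H, which is benzylic to the tetra-oxygenated ring A and alpha to OEt and therefore more hydridic than C2–H next to the less electron-rich ring B, water adds to the C4 oxocarbenium ion and the hemiketal loses ethanol to give the ketone, leaving C2 untouched under these neutral conditions.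

**Step 4**
Reactants: 7 (S)-2-(3,4-dimethoxyphenyl)-5,6,7-trimethoxychroman-4-one
Product: 9 (S)-2-(3,4-dimethoxyphenyl)-5-hydroxy-6,7-dimethoxychroman-4-one, via aryloxydichloroborane chelate 8 (not isolated)
Conditions: BCl3 (1.2 equiv), CH2Cl2, −78 to −20 °C; then H2O
Reagents that add atoms: none
Why: Chelation-controlled peri demethylation of an ortho-methoxy aryl ketone: BCl3 bridges C4=O and the 5-OMe oxygen in a six-membered chelate, chloride removes that methyl group by SN2, and the four methyl ethers that cannot chelate should survive at low temperature, where ring C is also not expected to open at C2.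

**Compound list**
1 | 3,4,5-trimethoxyphenol | COc1cc(O)cc(OC)c1OC | starting material
2 | 3,4-dimethoxybenzyl chloride | COc1ccc(CCl)cc1OC | starting material
3 | 5-[(3,4-dimethoxybenzyl)oxy]-1,2,3-trimethoxybenzene | COc1ccc(COc2cc(OC)c(OC)c(OC)c2)cc1OC | intermediate
4 | ethyl vinyl ether | C=COCC | starting material
5 | DDQH mixed acetal, 2,3-dichloro-5,6-dicyano-4-hydroxyphenyl 3,4,5-trimethoxyphenyl acetal of 3,4-dimethoxybenzaldehyde (racemic, not isolated; in equilibrium with the aryl oxocarbenium ion pair) | COc1ccc(C(Oc2cc(OC)c(OC)c(OC)c2)Oc2c(Cl)c(Cl)c(O)c(C#N)c2C#N)cc1OC | intermediate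
6 | (2S,4S)-2-(3,4-dimethoxyphenyl)-4-ethoxy-5,6,7-trimethoxychromane (2,4-cis) | COc1ccc([C@@H]2C[C@H](OCC)c3c(cc(OC)c(OC)c3OC)O2)cc1OC | intermediate
7 | (S)-2-(3,4-dimethoxyphenyl)-5,6,7-trimethoxychroman-4-one | COc1ccc([C@@H]2CC(=O)c3c(cc(OC)c(OC)c3OC)O2)cc1OC | intermediate
8 | (S)-5-(dichloroboryloxy)-2-(3,4-dimethoxyphenyl)-6,7-dimethoxychroman-4-one, boron chelated to C4=O (not isolated) | COc1ccc([C@@H]2CC(=O)c3c(cc(OC)c(OC)c3OB(Cl)Cl)O2)cc1OC | intermediate
9 | (S)-2-(3,4-dimethoxyphenyl)-5-hydroxy-6,7-dimethoxychroman-4-one | COc1ccc([C@@H]2CC(=O)c3c(cc(OC)c(OC)c3O)O2)cc1OC | target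

**Step count and risks**
Total steps: 4. Longest linear sequence: 4 steps (1 or 2 → 3 → 6 → 7 → 9).

Steps most likely to fail:

Step 2 (Proposed new method). The chiral phosphate may fail to out-compete ionisation of 5 with its own achiral DDQH counter-ion, giving poor facial selectivity at C2. The ethoxycarbenium ion may also take up a second vinyl ether before ring closure. The fallback keeps the same two-bond annulation but uses known chemistry and secures the configuration by resolution. It sets out from 3. DDQ in CH2Cl2/AcOH should give the racemic alpha-acetoxy ether (3,4-dimethoxyphenyl)(3,4,5-trimethoxyphenoxy)methyl acetate F1. SnCl4 in CH2Cl2 at −78 °C with 4 then effects the established Lewis-acid oxa-Povarov annulation to racemic 2-(3,4-dimethoxyphenyl)-4-ethoxy-5,6,7-trimethoxychromane F2 (C4 epimers). DDQ in wet CH2Cl2, as in step 3, converts this into racemic 2-(3,4-dimethoxyphenyl)-5,6,7-trimethoxychroman-4-one F3. Kinetic resolution by asymmetric transfer hydrogenation (RuCl[(R,R)-TsDPEN](p-cymene), HCO2H/Et3N, EtOAc, stopped near half conversion) should reduce the (2R) enantiomer to the cis alcohol (2R,4R)-2-(3,4-dimethoxyphenyl)-5,6,7-trimethoxychroman-4-ol F4, which is removed by chromatography. The unreacted ketone is 7, where the route is rejoined.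

Step 3. The C4 cation may eliminate to the 4-ethoxy-2H-chromene, and a second hydride abstraction at C2 would then aromatise ring C and destroy the stereocentre. Direct oxidation at C2–H may also compete. The fallback avoids hydride abstraction and sets out from 6. The very acid-labile trioxygenated benzylic ether is exchanged by SN1 solvolysis (PPTS cat., THF/H2O, rt) to (2S)-2-(3,4-dimethoxyphenyl)-5,6,7-trimethoxychroman-4-ol F5 (C4 epimers). Dess–Martin periodinane with NaHCO3 in CH2Cl2 then oxidises the alcohol to 7.

Step 4. The Lewis acid may open ring C at the O1–C2 bond (retro-oxa-Michael through the boron enolate) and re-close it, eroding the configuration at C2. The 6-methoxy group may also be attacked once the 5-O–boron chelate has formed. The fallback secures configurational purity after the demethylation instead of before it. It sets out from 7: the demethylation is run as in step 4, and the partly racemised product is submitted to the same transfer-hydrogenation kinetic resolution (RuCl[(R,R)-TsDPEN](p-cymene), HCO2H/Et3N, EtOAc). This should convert the (2R) enantiomer into (2R,4R)-2-(3,4-dimethoxyphenyl)-6,7-dimethoxychromane-4,5-diol F6, which is separated, and return 9.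

**Further compounds**
F1 | step 2 | (3,4-dimethoxyphenyl)(3,4,5-trimethoxyphenoxy)methyl acetate (racemic) | COc1ccc(C(OC(C)=O)Oc2cc(OC)c(OC)c(OC)c2)cc1OC
F2 | step 2 | racemic 2-(3,4-dimethoxyphenyl)-4-ethoxy-5,6,7-trimethoxychromane (C4 epimers) | COc1ccc(C2CC(OCC)c3c(cc(OC)c(OC)c3OC)O2)cc1OC
F3 | step 2 | racemic 2-(3,4-dimethoxyphenyl)-5,6,7-trimethoxychroman-4-one | COc1ccc(C2CC(=O)c3c(cc(OC)c(OC)c3OC)O2)cc1OC
F4 | step 2 | (2R,4R)-2-(3,4-dimethoxyphenyl)-5,6,7-trimethoxychroman-4-ol | COc1ccc([C@H]2C[C@@H](O)c3c(cc(OC)c(OC)c3OC)O2)cc1OC
F5 | step 3 | (2S)-2-(3,4-dimethoxyphenyl)-5,6,7-trimethoxychroman-4-ol (C4 epimers) | COc1ccc([C@@H]2CC(O)c3c(cc(OC)c(OC)c3OC)O2)cc1OC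
F6 | step 4 | (2R,4R)-2-(3,4-dimethoxyphenyl)-6,7-dimethoxychromane-4,5-diol | COc1ccc([C@H]2C[C@@H](O)c3c(cc(OC)c(OC)c3O)O2)cc1OC
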